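**Plan**

- Retrosynthesis: the angelate C–O bond, the formyl oxygen (back to an isopropenyl methyl), the carbinol C–H (back to an aryl methyl ketone) and the aryl–acetyl bond are cut first. The isopropenyl group is traced to a tertiary alcohol, and the C3–OAc bond, with inversion, to the C3–O bond of a cis-fused oxetane.
- Key cut: the oxetane is opened across C2–C3 and O–CMe2 to an ortho-formyl aryl 2-methylprop-1-enyl ether, itself made from 5-bromosalicylaldehyde (ring A) and methallyl chloride.
- Enabling feature: in ring B, C3 carries one oxygen and one hydrogen, and its neighbor C2 carries O1 and a carbon with two one-carbon arms. These are the atoms of a formyl C=O laid across the C=C of an aryl isobutenyl ether held ortho to it.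
- Forward order: ether formation and double-bond shift, one photocycloaddition that closes ring B and the oxetane together, oxetane opening by acetate, then acetyl (Stille), isopropenyl (dehydration), carbinol (transfer hydrogenation), angelate, and allylic oxidation to the enal.
- Stereochemistry: ring fusion forces C2/C3 cis in the photoadduct and acetate inverts C3, giving the 2,3-trans acetate. Absolute configuration at C2/C3 comes from a lipase resolution of that acetate, because a chiral Lewis acid on the formyl group would tie up the lone pair the photoreaction needs. The (R)-carbinol comes from catalyst-controlled transfer hydrogenation, and the Z-alkene from angelic acid.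

Key step: step 3

Assumption: Burkholderia cepacia lipase treats the fused aryl ring as the large carbinol substituent (Kazlauskas rule, as for indan-1-ol and chroman-4-ol), so it hydrolyses the (2S,3S)-acetate and leaves (2R,3R)-6.

Remark: compounds 5 and 6 are racemates; their names and SMILES show the enantiomer that is carried on.

**Route**

Step 1
Reactants: 1 5-bromo-2-hydroxybenzaldehyde; 2 3-chloro-2-methylprop-1-ene
Product: 3 5-bromo-2-[(2-methylprop-2-en-1-yl)oxy]benzaldehyde
Conditions: K2CO3, DMF, 60 °C
Reagents that add atoms: none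
Why: Williamson ether synthesis, in which the phenoxide displaces the primary allylic chloride and the aldehyde is not touched.

Step 2
Reactants: 3 5-bromo-2-[(2-methylprop-2-en-1-yl)oxy]benzaldehyde
Product: 4 5-bromo-2-[(2-methylprop-1-en-1-yl)oxy]benzaldehyde
Conditions: RuHCl(CO)(PPh3)3 (3 mol%), toluene, 90 °C
Reagents that add atoms: none
Why: Ruthenium-hydride olefin isomerization (hydrometalation, β-hydride elimination) moves the double bond into conjugation with oxygen; the gem-dimethyl terminus leaves no E/Z question and the temperature is far below that of a Claisen rearrangement.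

Step 3
Reactants: 4 5-bromo-2-[(2-methylprop-1-en-1-yl)oxy]benzaldehyde
Product: 5 racemic cis-fused 6-bromo-2,2-dimethyl-2a,7b-dihydro-2H-oxeto[3,2-b][1]benzofuran (drawn as the (2aR,7bS) enantiomer)
Conditions: hν (350 nm), degassed benzene (0.01 M), 20 °C
Reagents that add atoms: none
Why: Proposed new method: excitation at 350 nm and intersystem crossing give the n,π* triplet aldehyde, whose electrophilic oxygen adds to the nucleophilic CMe2 terminus of the enol ether (7-endo) to form a triplet 1,4-biradical with a benzylic radical at C3 and an α-aryloxy radical at C2, and after spin inversion these two centers couple. The closest known reaction types are intramolecular Paternò–Büchi reactions of aryl carbonyl compounds with tethered electron-rich alkenes and the intermolecular addition of aryl aldehydes to cyclic enol ethers, which places the carbonyl oxygen on the β-carbon in the same way. Ring B closes as a five-membered ring by the C2–C3 radical coupling across the one-atom ether tether, and the oxetane closes as a four-membered ring by O–CMe2 bond formation first and the same C2–C3 coupling second. The two new stereocenters (C2a and C7b of 5, later C2 and C3) are controlled by the ring fusion, since a four-membered ring can only be cis-fused to a five-membered one, so C2 has its final relative configuration and C3 carries its oxygen on the face that step 4 will vacate. The step needs fused rather than bridged regiochemistry and no attack on the arene; enol-ether polarity, the stabilized α-aryloxy radical and the far greater strain of the benzo-fused 2,6-dioxabicyclo[3.1.1]heptane alternative secure the first, and the one-atom tether makes ortho cycloaddition to ring A geometrically impossible. No chiral Lewis acid is used, because binding the formyl lone pair would remove the n,π* state on which the addition depends, so 5 forms as the racemate and the absolute configuration is fixed in step 5; at 350 nm neither the C–Br bond nor the product absorbs.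

Step 4
Reactants: 5 racemic cis-fused 6-bromo-2,2-dimethyl-2a,7b-dihydro-2H-oxeto[3,2-b][1]benzofuran
Product: 6 racemic trans-5-bromo-2-(2-hydroxypropan-2-yl)-2,3-dihydro-1-benzofuran-3-yl acetate (drawn as the (2R,3R) enantiomer)
Conditions: AcOH, NaOAc, 40 °C
Reagents that add atoms: acetic acid, CC(=O)O
Why: Acid-assisted nucleophilic opening of a strained 2-aryloxetane at its benzylic carbon: acetate attacks C3 from the convex face anti to the leaving oxygen, so C3 is inverted to the 2,3-trans acetate and the tertiary C–O bond stays; the buffer and the absence of a Lewis acid are meant to keep a free C3 cation, which could lose a proton or acetone to give the aromatic benzofuran, from forming.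

Step 5
Reactants: 6 racemic trans-5-bromo-2-(2-hydroxypropan-2-yl)-2,3-dihydro-1-benzofuran-3-yl acetate
Product: 7 (2R,3R)-5-bromo-2-(2-hydroxypropan-2-yl)-2,3-dihydro-1-benzofuran-3-yl acetate (single enantiomer)
Conditions: Burkholderia cepacia lipase (immobilized), aqueous KH2PO4/K2HPO4 buffer (pH 7)/t-BuOMe, 30 °C, stopped just beyond half conversion
Reagents that add atoms: none
Why: Lipase-catalyzed kinetic resolution by enantioselective hydrolysis of a secondary benzylic acetate: the (2S,3S)-acetate is cleaved to the diol and the (2R,3R)-acetate is recovered, which fixes the absolute configuration of C2 and C3.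

Step 6
Reactants: 7 (2R,3R)-5-bromo-2-(2-hydroxypropan-2-yl)-2,3-dihydro-1-benzofuran-3-yl acetate; 8 tributyl(1-ethoxyvinyl)stannane
Product: 10 (2R,3R)-5-acetyl-2-(2-hydroxypropan-2-yl)-2,3-dihydro-1-benzofuran-3-yl acetate, via 1-ethoxyvinyl arene 9 (not isolated)
Conditions: Pd(PPh3)4 (5 mol%), toluene, 100 °C; then 0.5 M aq. HCl, THF, 0 °C
Reagents that add atoms: water, O
Why: Stille coupling (oxidative addition of the aryl bromide to zerovalent palladium, transmetalation from tin, reductive elimination) gives the α-aryl enol ether, which mild aqueous acid hydrolyses to the methyl ketone; the coupling is placed before the dehydration so that zerovalent palladium never meets the allylic aryl ether of the isopropenyl compounds.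

Step 7
Reactants: 10 (2R,3R)-5-acetyl-2-(2-hydroxypropan-2-yl)-2,3-dihydro-1-benzofuran-3-yl acetate
Product: 12 (2S,3R)-5-acetyl-2-(prop-1-en-2-yl)-2,3-dihydro-1-benzofuran-3-yl acetate, via tertiary sulfamate ester 11 (not isolated)
Conditions: Burgess reagent, toluene, 20 → 60 °C
Reagents that add atoms: none
Why: Burgess dehydration (syn-elimination through the tertiary sulfamate ester) should take one of the six methyl hydrogens rather than the single hindered C2–H that is deactivated by O1 and the acetoxy-bearing C3, as is usual for 2-(2-hydroxypropan-2-yl)-2,3-dihydrobenzofurans; no stereocenter is touched and the C2 descriptor changes from R to S only through the priority rules.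

Step 8
Reactants: 12 (2S,3R)-5-acetyl-2-(prop-1-en-2-yl)-2,3-dihydro-1-benzofuran-3-yl acetate
Product: 13 (2S,3R)-5-[(1R)-1-hydroxyethyl]-2-(prop-1-en-2-yl)-2,3-dihydro-1-benzofuran-3-yl acetate
Conditions: RuCl[(R,R)-TsDPEN](p-cymene) (1 mol%), HCO2H/Et3N (5:2), EtOAc, 30 °C
Reagents that add atoms: none
Why: Noyori–Ikariya asymmetric transfer hydrogenation: the (R,R)-TsDPEN ruthenium hydride delivers hydride to the Si face of the aryl methyl ketone to give the (R)-carbinol under catalyst control, and it leaves the isolated alkene and the acetate alone.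

Step 9
Reactants: 13 (2S,3R)-5-[(1R)-1-hydroxyethyl]-2-(prop-1-en-2-yl)-2,3-dihydro-1-benzofuran-3-yl acetate; 14 angelic acid
Product: 16 (1R)-1-[(2S,3R)-3-acetoxy-2-(prop-1-en-2-yl)-2,3-dihydro-1-benzofuran-5-yl]ethyl (2Z)-2-methylbut-2-enoate, via angelic 2,4,6-trichlorobenzoic anhydride 15 (not isolated)
Conditions: 14, 2,4,6-trichlorobenzoyl chloride, Et3N, toluene, 20 °C; then 13, 75 °C (no DMAP)
Reagents that add atoms: none
Why: Yamaguchi esterification: the alcohol attacks the less hindered angeloyl carbonyl of the mixed anhydride, and leaving out a nucleophilic pyridine catalyst avoids the reversible conjugate addition that turns the Z angelate into the E tiglate; the carbinol center is retained because the bond is made at oxygen.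

Step 10
Reactants: 16 (1R)-1-[(2S,3R)-3-acetoxy-2-(prop-1-en-2-yl)-2,3-dihydro-1-benzofuran-5-yl]ethyl (2Z)-2-methylbut-2-enoate
Product: 17 (1R)-1-[(2S,3R)-3-acetoxy-2-(3-hydroxyprop-1-en-2-yl)-2,3-dihydro-1-benzofuran-5-yl]ethyl (2Z)-2-methylbut-2-enoate
Conditions: SeO2 (0.5 equiv), t-BuOOH (3 equiv), CH2Cl2, 20 °C
Reagents that add atoms: selenium dioxide, O=[Se]=O; tert-butyl hydroperoxide, CC(C)(C)OO
Why: Selenium dioxide allylic oxidation (ene reaction, then [2,3]-sigmatropic shift) should pick the electron-rich 1,1-disubstituted isopropenyl alkene and oxidize its methyl group (CH3 before CH), while the electron-poor conjugated angelate alkene does not react at room temperature; any material oxidized further would already be 18.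

Step 11
Reactants: 17 (1R)-1-[(2S,3R)-3-acetoxy-2-(3-hydroxyprop-1-en-2-yl)-2,3-dihydro-1-benzofuran-5-yl]ethyl (2Z)-2-methylbut-2-enoate
Product: 18 (1R)-1-[(2S,3R)-3-acetoxy-2-(3-oxoprop-1-en-2-yl)-2,3-dihydro-1-benzofuran-5-yl]ethyl (2Z)-2-methylbut-2-enoate
Conditions: MnO2 (activated, excess), CH2Cl2, 20 °C
Reagents that add atoms: none
Why: Manganese dioxide oxidation of a primary allylic alcohol to the enal under neutral conditions, which spares both esters, the Z-alkene and all three stereocenters.

**Compound list**

1 | 5-bromo-2-hydroxybenzaldehyde | O=Cc1cc(Br)ccc1O | starting material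
2 | 3-chloro-2-methylprop-1-ene | C=C(C)CCl | starting material
3 | 5-bromo-2-[(2-methylprop-2-en-1-yl)oxy]benzaldehyde | C=C(C)COc1ccc(Br)cc1C=O | intermediate
4 | 5-bromo-2-[(2-methylprop-1-en-1-yl)oxy]benzaldehyde | CC(C)=COc1ccc(Br)cc1C=O | intermediate
5 | racemic cis-fused 6-bromo-2,2-dimethyl-2a,7b-dihydro-2H-oxeto[3,2-b][1]benzofuran (drawn as the (2aR,7bS) enantiomer) | CC3(C)[C@@H]1Oc2ccc(Br)cc2[C@@H]1O3 | intermediate
6 | racemic trans-5-bromo-2-(2-hydroxypropan-2-yl)-2,3-dihydro-1-benzofuran-3-yl acetate (drawn as the (2R,3R) enantiomer) | CC(C)(O)[C@@H]1Oc2ccc(Br)cc2[C@H]1OC(C)=O | intermediate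
7 | (2R,3R)-5-bromo-2-(2-hydroxypropan-2-yl)-2,3-dihydro-1-benzofuran-3-yl acetate (single enantiomer) | CC(C)(O)[C@@H]1Oc2ccc(Br)cc2[C@H]1OC(C)=O | intermediate
8 | tributyl(1-ethoxyvinyl)stannane | CCCC[Sn](CCCC)(CCCC)C(=C)OCC | starting material
9 | (2R,3R)-5-(1-ethoxyethenyl)-2-(2-hydroxypropan-2-yl)-2,3-dihydro-1-benzofuran-3-yl acetate (not isolated) | CC(C)(O)[C@@H]1Oc2ccc(C(=C)OCC)cc2[C@H]1OC(C)=O | intermediate
10 | (2R,3R)-5-acetyl-2-(2-hydroxypropan-2-yl)-2,3-dihydro-1-benzofuran-3-yl acetate | CC(C)(O)[C@@H]1Oc2ccc(C(C)=O)cc2[C@H]1OC(C)=O | intermediate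
11 | methyl N-[({2-[(2R,3R)-3-acetoxy-5-acetyl-2,3-dihydro-1-benzofuran-2-yl]propan-2-yl}oxy)sulfonyl]carbamate (not isolated) | COC(=O)NS(=O)(=O)OC(C)(C)[C@@H]1Oc2ccc(C(C)=O)cc2[C@H]1OC(C)=O | intermediate
12 | (2S,3R)-5-acetyl-2-(prop-1-en-2-yl)-2,3-dihydro-1-benzofuran-3-yl acetate | C=C(C)[C@@H]1Oc2ccc(C(C)=O)cc2[C@H]1OC(C)=O | intermediate
13 | (2S,3R)-5-[(1R)-1-hydroxyethyl]-2-(prop-1-en-2-yl)-2,3-dihydro-1-benzofuran-3-yl acetate | C=C(C)[C@@H]1Oc2ccc([C@@H](C)O)cc2[C@H]1OC(C)=O | intermediate
14 | angelic acid, (2Z)-2-methylbut-2-enoic acid | C/C=C(/C)C(=O)O | starting material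
15 | (2Z)-2-methylbut-2-enoic 2,4,6-trichlorobenzoic anhydride (not isolated) | C/C=C(/C)C(=O)OC(=O)c1c(Cl)cc(Cl)cc1Cl | intermediate
16 | (1R)-1-[(2S,3R)-3-acetoxy-2-(prop-1-en-2-yl)-2,3-dihydro-1-benzofuran-5-yl]ethyl (2Z)-2-methylbut-2-enoate | C=C(C)[C@@H]1Oc2ccc([C@@H](C)OC(=O)/C(C)=C\C)cc2[C@H]1OC(C)=O | intermediate
17 | (1R)-1-[(2S,3R)-3-acetoxy-2-(3-hydroxyprop-1-en-2-yl)-2,3-dihydro-1-benzofuran-5-yl]ethyl (2Z)-2-methylbut-2-enoate | C=C(CO)[C@@H]1Oc2ccc([C@@H](C)OC(=O)/C(C)=C\C)cc2[C@H]1OC(C)=O | intermediate
18 | (1R)-1-[(2S,3R)-3-acetoxy-2-(3-oxoprop-1-en-2-yl)-2,3-dihydro-1-benzofuran-5-yl]ethyl (2Z)-2-methylbut-2-enoate | C=C(C=O)[C@@H]1Oc2ccc([C@@H](C)OC(=O)/C(C)=C\C)cc2[C@H]1OC(C)=O | target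

**Totals**

Total steps: 11. Longest linear sequence: 11 steps (1 to 18); compounds 2, 8 and 14 enter as single reagents.

**Steps most likely to fail**

Step 3 (photocycloaddition). The triplet may decay without closing because the one-atom tether strains the approach of the carbonyl oxygen to the alkene terminus; it may close to the bridged acetal instead; or the aryl bromide may be lost by C–Br homolysis. The fallback uses known chemistry, sets out from 1 and comes back at 6, and so also bypasses the oxetane opening of step 4.
- Addition of 2-methylprop-1-enylmagnesium bromide (excess, THF, 0 °C) to 1 gives racemic 4-bromo-2-(1-hydroxy-3-methylbut-2-en-1-yl)phenol F1.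
- Epoxidation with mCPBA/NaHCO3 in CH2Cl2 at 0 °C, directed by the allylic hydroxyl under 1,3-allylic strain, gives the threo epoxy alcohol 4-bromo-2-[(3,3-dimethyloxiran-2-yl)(hydroxy)methyl]phenol F2.
- With K2CO3 in MeOH the phenoxide opens the epoxide at its secondary carbon (5-exo, inversion) to racemic trans-5-bromo-2-(2-hydroxypropan-2-yl)-2,3-dihydro-1-benzofuran-3-ol F3.
- Ac2O/pyridine at 0 °C acetylates only the secondary hydroxyl and gives 6.

Step 5 (lipase resolution). The enzyme may not accept an acetate flanked by a fused arene and a carbon bearing a tertiary carbinol, or may discriminate the enantiomers poorly. The fallback replaces kinetic resolution by separation of diastereomers, sets out from 5 and comes back at 7.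
- Racemic 5 is opened under the buffered conditions of step 4, with (2S)-2-methoxy-2-phenylacetic acid and sodium (2S)-2-methoxy-2-phenylacetate in MeCN at 40 °C in place of acetic acid and NaOAc.
- This gives (2R,3R)-5-bromo-2-(2-hydroxypropan-2-yl)-2,3-dihydro-1-benzofuran-3-yl (2S)-2-methoxy-2-phenylacetate F4 and its (2S,3S)-configured diastereomer F5, which are separated by chromatography or crystallization.
- Methanolysis of F4 (K2CO3, MeOH, 0 °C) gives (2R,3R)-5-bromo-2-(2-hydroxypropan-2-yl)-2,3-dihydro-1-benzofuran-3-ol F6.
- Ac2O/pyridine at 0 °C converts F6 into 7.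

Step 9 (angeloylation). The Z-alkene may isomerize to the E (tiglate) isomer during acyl transfer, or acylation of the secondary benzylic alcohol may be too slow without a nucleophilic catalyst and the carbinol may ionize on prolonged heating. The fallback builds the Z-alkene after the ester bond, sets out from 13 and comes back at 16.
- 13 is esterified with 2-[bis(2,2,2-trifluoroethoxy)phosphoryl]propanoic acid (EDC·HCl, catalytic DMAP, CH2Cl2, 0 °C) to (1R)-1-[(2S,3R)-3-acetoxy-2-(prop-1-en-2-yl)-2,3-dihydro-1-benzofuran-5-yl]ethyl 2-[bis(2,2,2-trifluoroethoxy)phosphoryl]propanoate F7.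
- Still–Gennari olefination (KN(SiMe3)2, 18-crown-6, THF, −78 °C, then acetaldehyde) forms the Z-trisubstituted alkene and gives 16.

**Further compounds**

F1 | step 3 | racemic 4-bromo-2-(1-hydroxy-3-methylbut-2-en-1-yl)phenol | CC(C)=CC(O)c1cc(Br)ccc1O
F2 | step 3 | racemic threo 4-bromo-2-{(R)-[(2S)-3,3-dimethyloxiran-2-yl](hydroxy)methyl}phenol (one enantiomer drawn) | CC1(C)O[C@H]1[C@H](O)c1cc(Br)ccc1O
F3 | step 3 | racemic trans-5-bromo-2-(2-hydroxypropan-2-yl)-2,3-dihydro-1-benzofuran-3-ol (drawn as the (2R,3R) enantiomer) | CC(C)(O)[C@@H]1Oc2ccc(Br)cc2[C@H]1O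
F4 | step 5 | (2R,3R)-5-bromo-2-(2-hydroxypropan-2-yl)-2,3-dihydro-1-benzofuran-3-yl (2S)-2-methoxy-2-phenylacetate | CC(C)(O)[C@@H]1Oc2ccc(Br)cc2[C@H]1OC(=O)[C@@H](OC)c1ccccc1
F5 | step 5 | (2S,3S)-5-bromo-2-(2-hydroxypropan-2-yl)-2,3-dihydro-1-benzofuran-3-yl (2S)-2-methoxy-2-phenylacetate | CC(C)(O)[C@H]1Oc2ccc(Br)cc2[C@@H]1OC(=O)[C@@H](OC)c1ccccc1
F6 | step 5 | (2R,3R)-5-bromo-2-(2-hydroxypropan-2-yl)-2,3-dihydro-1-benzofuran-3-ol (single enantiomer) | CC(C)(O)[C@@H]1Oc2ccc(Br)cc2[C@H]1O
F7 | step 9 | (1R)-1-[(2S,3R)-3-acetoxy-2-(prop-1-en-2-yl)-2,3-dihydro-1-benzofuran-5-yl]ethyl 2-[bis(2,2,2-trifluoroethoxy)phosphoryl]propanoate (both epimers at the phosphonate carbon) | C=C(C)[C@@H]1Oc2ccc([C@@H](C)OC(=O)C(C)P(=O)(OCC(F)(F)F)OCC(F)(F)F)cc2[C@H]1OC(C)=O
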